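**Retrosynthetic overview**

1. The phenol is unmasked last (benzyl ether). Before that, the C3–CH2Ar bond is cut: alkylation of the enolate of (R)-4-(3,4-dimethoxybenzyl)butyrolactone with a protected syringyl bromide, trans to the C4 substituent, sets C3.
2. The γ-lactone, the only ring that is made, is formed in one operation from an acyclic (Z)-alkenyl sulfoxide and dichloroketene. A sulfonium [3,3] shift makes C3–C4, carboxylate-to-thionium closure makes O1–C5, and the chirality moves from sulfur to C4.
3. Enabling feature: in the lactone ring C5 is an O-bound CH2 with no carbon substituent and C3 is an enolisable CH. C5 can therefore carry a p-tolylthio group and C3 two chlorines for one step. C4=C5 is then a vinyl sulfoxide with the stereogenic sulfur on C5, and O1–C2(=O)–C3 is a ketene. Bu3SnH strips S and Cl afterwards.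
4. The sulfoxide comes from 3,4-dimethoxybenzyl bromide, an acetylene Grignard reagent and menthyl p-toluenesulfinate; the Z geometry comes from semihydrogenation.

Key step: step 4

Remark: the sense of sulfur-to-carbon chirality transfer in step 4 is assigned from the chair model given there. If the opposite sense were found, the commercially available enantiomeric sulfinate, (1S,2R,5S)-menthyl (R)-p-toluenesulfinate, would be used in step 2 with no other change.

**Route**

Step 1
Reactants: 1 3,4-dimethoxybenzyl bromide
Product: 2 1,2-dimethoxy-4-(prop-2-yn-1-yl)benzene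
Conditions: HC≡CMgBr (2.5 equiv), CuCl (10 mol %), THF, 0 → 50 °C
Reagents that add atoms: ethynylmagnesium bromide, C#C[Mg]Br
Why: Copper-catalysed cross-coupling of an alkynyl Grignard reagent with a reactive benzylic bromide (SN2-type C(sp)–C(sp3) bond formation) should give the skipped aryl alkyne, the excess of acetylide limiting double benzylation; no stereocentre is formed.

Step 2
Reactants: 2 1,2-dimethoxy-4-(prop-2-yn-1-yl)benzene; 3 (1R,2S,5R)-menthyl (S)-p-toluenesulfinate
Product: 5 (S)-1,2-dimethoxy-4-[3-(p-tolylsulfinyl)prop-2-yn-1-yl]benzene, via alkynylmagnesium bromide 4 (not isolated)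
Conditions: EtMgBr (1.0 equiv), THF, 0 °C → rt; then added to 3 (1.0 equiv) in toluene, −20 °C; aq NH4Cl
Reagents that add atoms: none
Why: Andersen sulfoxide synthesis: the alkynyl Grignard 4, formed by deprotonation of the terminal alkyne, displaces mentholate at sulfur with inversion, which fixes the (S)-configured sulfur of 5, and inverse addition at low temperature should avoid a second displacement and propargyl–allenyl isomerisation.

Step 3
Reactants: 5 (S)-1,2-dimethoxy-4-[3-(p-tolylsulfinyl)prop-2-yn-1-yl]benzene
Product: 6 (R)-1,2-dimethoxy-4-[(Z)-3-(p-tolylsulfinyl)prop-2-en-1-yl]benzene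
Conditions: H2 (1 atm, stopped after 1 equiv), RhCl(PPh3)3 (5 mol %), benzene, rt
Reagents that add atoms: none
Why: Homogeneous syn-hydrogenation of the alkynyl sulfoxide on RhCl(PPh3)3 should stop at the Z alkene, whose geometry is set by cis delivery of both hydrogens, and it leaves sulfur untouched (the descriptor changes from S to R only because the alkenyl group ranks below p-tolyl).

Step 4
Reactants: 6 (R)-1,2-dimethoxy-4-[(Z)-3-(p-tolylsulfinyl)prop-2-en-1-yl]benzene
Product: 9 (4S,5R)-3,3-dichloro-4-(3,4-dimethoxybenzyl)-5-(p-tolylthio)dihydrofuran-2(3H)-one, via acyloxysulfonium enolate 7 (not isolated), via thionium carboxylate 8 (not isolated)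
Conditions: Cl3CCOCl (2.5 equiv, slow addition), Zn–Cu couple (5 equiv), Et2O, 35 °C
Reagents that add atoms: dichloroketene, O=C=C(Cl)Cl, made in the flask from trichloroacetyl chloride, ClC(Cl)(Cl)C(Cl)=O
Why: The sulfinyl oxygen of 6 adds to the carbonyl carbon of dichloroketene (made in the flask from Cl3CCOCl and Zn) to give the acyloxysulfonium enolate 7, a charge-accelerated [3,3]-sigmatropic shift then makes the C3–C4 bond while the S–O bond breaks, and the resulting thionium carboxylate 8 collapses by O1–C5 bond formation. The closest known reaction type is the dichloroketene lactonisation of enantiopure 1-alkenyl p-tolyl sulfoxides (Marino lactonisation, an additive Pummerer process), applied here to a new alkenyl sulfoxide. The lactone ring closes by 5-exo-trig attack of the carboxylate oxygen on the thionium carbon. C4 is controlled by the stereogenic sulfur: in the chair transition state the p-tolyl group is pseudo-equatorial and the sulfur lone pair faces the cis CH2Ar group, so the enolate carbon is delivered to the alkene face that carries the S–O bond, which for (R)-sulfur and Z geometry is the face leading to the 4R centre of the target (4S in 9 only because the CCl2 carbon outranks C5); C5 follows from suprafacial addition across the Z alkene and is erased in step 5. The step needs O-acylation and rearrangement to outrun ketene [2+2] cycloaddition, loss of the benzylic proton and arene capture of the thionium ion, and it needs one reacting rotamer about the S–C bond: the electron-poor alkene, the base-free Zn conditions, the intramolecular carboxylate and the allylic strain of the Z alkene should secure this.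

Step 5
Reactants: 9 (4S,5R)-3,3-dichloro-4-(3,4-dimethoxybenzyl)-5-(p-tolylthio)dihydrofuran-2(3H)-one
Product: 10 (R)-4-(3,4-dimethoxybenzyl)dihydrofuran-2(3H)-one
Conditions: Bu3SnH (4 equiv), AIBN (0.2 equiv), toluene, 110 °C; KF work-up
Reagents that add atoms: none
Why: Radical chain reduction with Bu3SnH should remove both α-carbonyl chlorines and cleave the C5–S bond of the O,S-acetal through the oxygen-stabilised C5 radical, while the C4 stereocentre, which never becomes a radical or an enolisable position, is kept.

Step 6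
Reactants: 11 syringaldehyde (4-hydroxy-3,5-dimethoxybenzaldehyde)
Product: 12 4-(benzyloxy)-3,5-dimethoxybenzaldehyde
Conditions: BnBr (1.1 equiv), K2CO3 (1.5 equiv), DMF, 60 °C
Reagents that add atoms: benzyl bromide, BrCc1ccccc1
Why: Williamson ether synthesis on the acidic, para-formyl-activated phenol should proceed cleanly despite the two flanking methoxy groups.

Step 7
Reactants: 12 4-(benzyloxy)-3,5-dimethoxybenzaldehyde
Product: 13 [4-(benzyloxy)-3,5-dimethoxyphenyl]methanol
Conditions: NaBH4 (0.5 equiv), MeOH, 0 °C
Reagents that add atoms: none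
Why: Borohydride reduction of an aryl aldehyde to the benzylic alcohol is chemoselective and leaves the benzyl ether intact.

Step 8
Reactants: 13 [4-(benzyloxy)-3,5-dimethoxyphenyl]methanol
Product: 14 2-(benzyloxy)-5-(bromomethyl)-1,3-dimethoxybenzene
Conditions: PBr3 (0.4 equiv), Et2O, 0 °C; used at once
Reagents that add atoms: phosphorus tribromide, BrP(Br)Br
Why: Bromination of a benzylic alcohol with PBr3 (displacement of the phosphite ester by bromide) should give the labile electron-rich benzylic bromide, which is used without storage.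

Step 9
Reactants: 10 (R)-4-(3,4-dimethoxybenzyl)dihydrofuran-2(3H)-one; 14 2-(benzyloxy)-5-(bromomethyl)-1,3-dimethoxybenzene
Product: 16 (3R,4R)-3-[4-(benzyloxy)-3,5-dimethoxybenzyl]-4-(3,4-dimethoxybenzyl)dihydrofuran-2(3H)-one, via lithium enolate 15 (not isolated)
Conditions: LiN(SiMe3)2 (1.1 equiv), THF, −78 °C; then 14 (1.1 equiv), DMPU (2 equiv), −78 → −40 °C
Reagents that add atoms: none
Why: Alkylation of the lactone lithium enolate 15 with the benzylic bromide should occur anti to the C4 benzyl group (1,2-induction in the five-membered enolate), which sets C3 as R and gives the trans lactone; this is the standard α-benzylation of β-benzyl-γ-butyrolactones.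

Step 10
Reactants: 16 (3R,4R)-3-[4-(benzyloxy)-3,5-dimethoxybenzyl]-4-(3,4-dimethoxybenzyl)dihydrofuran-2(3H)-one
Product: 17 (3R,4R)-4-(3,4-dimethoxybenzyl)-3-(4-hydroxy-3,5-dimethoxybenzyl)dihydrofuran-2(3H)-one
Conditions: H2 (1 atm), 10% Pd/C, EtOAc, rt
Reagents that add atoms: none
Why: Hydrogenolysis of the benzyl aryl ether on Pd/C should free the phenol under neutral conditions without touching the lactone or either stereocentre.

**Compound list**

1 | 3,4-dimethoxybenzyl bromide | COc1ccc(CBr)cc1OC | starting material
2 | 1,2-dimethoxy-4-(prop-2-yn-1-yl)benzene | COc1ccc(CC#C)cc1OC | intermediate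
3 | (1R,2S,5R)-menthyl (S)-p-toluenesulfinate | Cc1ccc(cc1)[S@@](=O)O[C@@H]1C[C@H](C)CC[C@H]1C(C)C | starting material
4 | [3-(3,4-dimethoxyphenyl)prop-1-yn-1-yl]magnesium bromide (not isolated) | COc1ccc(CC#C[Mg]Br)cc1OC | intermediate
5 | (S)-1,2-dimethoxy-4-[3-(p-tolylsulfinyl)prop-2-yn-1-yl]benzene | Cc1ccc(cc1)[S@](=O)C#CCc1ccc(OC)c(OC)c1 | intermediate
6 | (R)-1,2-dimethoxy-4-[(Z)-3-(p-tolylsulfinyl)prop-2-en-1-yl]benzene | Cc1ccc(cc1)[S@](=O)/C=C\Cc1ccc(OC)c(OC)c1 | intermediate
7 | acyloxysulfonium enolate: 2,2-dichloro-1-{[(Z)-3-(3,4-dimethoxyphenyl)prop-1-en-1-yl](p-tolyl)sulfoniooxy}ethen-1-olate (not isolated) | Cc1ccc(cc1)[S@+](OC([O-])=C(Cl)Cl)/C=C\Cc1ccc(OC)c(OC)c1 | intermediate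
8 | thionium carboxylate: (S)-2,2-dichloro-3-(3,4-dimethoxybenzyl)-4-(p-tolylsulfaniumylidene)butanoate (not isolated) | COc1ccc(C[C@@H](C=[S+]c2ccc(C)cc2)C(Cl)(Cl)C([O-])=O)cc1OC | intermediate
9 | (4S,5R)-3,3-dichloro-4-(3,4-dimethoxybenzyl)-5-(p-tolylthio)dihydrofuran-2(3H)-one (expected 4,5-cis isomer) | COc1ccc(C[C@H]2[C@@H](Sc3ccc(C)cc3)OC(=O)C2(Cl)Cl)cc1OC | intermediate
10 | (R)-4-(3,4-dimethoxybenzyl)dihydrofuran-2(3H)-one | COc1ccc(C[C@H]2COC(=O)C2)cc1OC | intermediate
11 | syringaldehyde (4-hydroxy-3,5-dimethoxybenzaldehyde) | COc1cc(C=O)cc(OC)c1O | starting material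
12 | 4-(benzyloxy)-3,5-dimethoxybenzaldehyde | COc1cc(C=O)cc(OC)c1OCc1ccccc1 | intermediate
13 | [4-(benzyloxy)-3,5-dimethoxyphenyl]methanol | COc1cc(CO)cc(OC)c1OCc1ccccc1 | intermediate
14 | 2-(benzyloxy)-5-(bromomethyl)-1,3-dimethoxybenzene | COc1cc(CBr)cc(OC)c1OCc1ccccc1 | intermediate
15 | lithium (R)-4-(3,4-dimethoxybenzyl)-4,5-dihydrofuran-2-olate (not isolated) | COc1ccc(C[C@H]2COC([O-])=C2)cc1OC.[Li+] | intermediate
16 | (3R,4R)-3-[4-(benzyloxy)-3,5-dimethoxybenzyl]-4-(3,4-dimethoxybenzyl)dihydrofuran-2(3H)-one | COc1ccc(C[C@H]2COC(=O)[C@@H]2Cc2cc(OC)c(OCc3ccccc3)c(OC)c2)cc1OC | intermediate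
17 | (3R,4R)-4-(3,4-dimethoxybenzyl)-3-(4-hydroxy-3,5-dimethoxybenzyl)dihydrofuran-2(3H)-one | COc1ccc(C[C@H]2COC(=O)[C@@H]2Cc2cc(OC)c(O)c(OC)c2)cc1OC | target

**Step count**

Total step count: 10. Longest linear sequence: 7 steps (steps 1–5, 9 and 10, from compound 1).

**Steps most likely to fail**

Step 4. The acyloxysulfonium enolate may leak into a vinylogous Pummerer pathway by loss of the doubly activated benzylic proton. The thionium ion may be captured by the electron-rich dimethoxyphenyl ring before the carboxylate closes. A minor rotamer about the S–C bond may react and lower the transfer of chirality. The fallback replaces sulfur-to-carbon chirality transfer by auxiliary-controlled alkylation and sets out from compound 1.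
- (R)-4-Benzyloxazolidin-2-one is acylated with 4-tert-butoxy-4-oxobutanoic acid (t-BuCOCl, Et3N, LiCl, THF, −20 °C → rt) to give tert-butyl 4-[(R)-4-benzyl-2-oxooxazolidin-3-yl]-4-oxobutanoate F1.
- Its sodium enolate (NaN(SiMe3)2, THF, −78 °C) is alkylated with 1 in an Evans alkylation, anti to the auxiliary benzyl group, to give tert-butyl (R)-4-[(R)-4-benzyl-2-oxooxazolidin-3-yl]-3-(3,4-dimethoxybenzyl)-4-oxobutanoate F2.
- LiBH4 (THF, 1 equiv H2O, 0 °C) reduces the imide carbonyl and releases the auxiliary to give tert-butyl (R)-3-(3,4-dimethoxybenzyl)-4-hydroxybutanoate F3.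
- CF3CO2H in CH2Cl2 cleaves the tert-butyl ester and closes the lactone, and the route is rejoined at compound 10 (step 9).

Step 5. Homolysis of the C5–S bond of the O,S-acetal may lag behind dechlorination, so that the reduction stalls at the thio lactone, and tin residues may be carried forward. The fallback is a polar, stepwise removal and sets out from compound 9.
- Zn dust in AcOH (rt) removes both chlorines to give (4R,5R)-4-(3,4-dimethoxybenzyl)-5-(p-tolylthio)dihydrofuran-2(3H)-one F4.
- Thiophilic hydrolysis of the O,S-acetal (AgNO3, 2,6-lutidine, aq THF) gives the lactol (4R)-4-(3,4-dimethoxybenzyl)-5-hydroxydihydrofuran-2(3H)-one F5.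
- NaBH4 (EtOH, 0 °C) reduces the open 4-oxo acid form of the lactol, and acidification (2 M HCl) relactonises to compound 10, where the route is rejoined.

Step 3. Over-reduction to the saturated sulfoxide, or rhodium hydride mediated migration or Z-to-E isomerisation of the skipped alkene, would erode the enantiomeric purity downstream, because E and Z isomers transfer chirality in opposite senses. The fallback fixes the alkene geometry before the C–S bond is made; it sets out from compound 2 and bypasses compound 5.
- Iodination of the terminal alkyne (N-iodosuccinimide, AgNO3 cat., acetone) gives 4-(3-iodoprop-2-yn-1-yl)-1,2-dimethoxybenzene F6.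
- cis-Reduction with diimide (2-nitrobenzenesulfonyl hydrazide, Et3N, THF/i-PrOH, rt) gives 4-[(Z)-3-iodoprop-2-en-1-yl]-1,2-dimethoxybenzene F7.
- Iodine–lithium exchange (t-BuLi, 2 equiv, Et2O, −78 °C), transmetalation with MgBr2·OEt2 and addition to sulfinate 3 (Andersen synthesis, inversion at sulfur, retention of alkene geometry) give compound 6, where the route is rejoined.

**Further compounds**

F1 | step 4 | tert-butyl 4-[(R)-4-benzyl-2-oxooxazolidin-3-yl]-4-oxobutanoate | CC(C)(C)OC(=O)CCC(=O)N1C(=O)OC[C@H]1Cc1ccccc1
F2 | step 4 | tert-butyl (R)-4-[(R)-4-benzyl-2-oxooxazolidin-3-yl]-3-(3,4-dimethoxybenzyl)-4-oxobutanoate | CC(C)(C)OC(=O)C[C@@H](Cc1ccc(OC)c(OC)c1)C(=O)N1C(=O)OC[C@H]1Cc1ccccc1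
F3 | step 4 | tert-butyl (R)-3-(3,4-dimethoxybenzyl)-4-hydroxybutanoate | CC(C)(C)OC(=O)C[C@@H](Cc1ccc(OC)c(OC)c1)CO
F4 | step 5 | (4R,5R)-4-(3,4-dimethoxybenzyl)-5-(p-tolylthio)dihydrofuran-2(3H)-one | COc1ccc(C[C@H]2[C@@H](Sc3ccc(C)cc3)OC(=O)C2)cc1OC
F5 | step 5 | (4R)-4-(3,4-dimethoxybenzyl)-5-hydroxydihydrofuran-2(3H)-one | COc1ccc(C[C@H]2C(O)OC(=O)C2)cc1OC
F6 | step 3 | 4-(3-iodoprop-2-yn-1-yl)-1,2-dimethoxybenzene | COc1ccc(CC#CI)cc1OC
F7 | step 3 | 4-[(Z)-3-iodoprop-2-en-1-yl]-1,2-dimethoxybenzene | COc1ccc(C/C=C\I)cc1OC
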